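The butenolide (furan-2(5H)-one ring) is disconnected at its C4–C5 bond, between the chain-bearing ring carbon C4 and the O-bound methylene C5. Both are acceptor carbons (C4 the enoate β-carbon, C5 an oxygenated carbon), so the key step reverses the polarity of C5: an intramolecular Stille coupling of a (tributylstannyl)methyl (Z)-3-triflyloxy-2-enoate, whose ester already links O1, C2 and C3, closes the five-membered ring. The precursor is an open-chain β-keto ester made by a Blaise reaction on a nitrile that unites the (S)-γ-cyclogeranyl unit (copper-catalysed asymmetric allylic alkylation) with a geranyl-derived chain.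

Key step: step 14

Assumption: in step 4 the ligand antipode that leads to the (S)-product is used, and in the fallback to step 4 the lipase is taken to acylate the (R)-alcohol faster (if it prefers the (S)-alcohol, the (S)-acetate is collected and methanolysed to 8).

Step 1
Reactants: 1 3-methylcyclohex-2-en-1-one
Product: 3 3,3-dimethylcyclohex-1-en-1-yl trifluoromethanesulfonate, via lithium enolate 2 (not isolated)
Conditions: MeLi (2 equiv), CuI (1 equiv), Et2O, 0 °C; then 1; then PhNTf2, THF, 0 °C to rt
Reagents that add atoms: lithium dimethylcuprate (made in the flask from MeLi and CuI) [Li+].C[Cu-]C; N-phenylbis(trifluoromethanesulfonimide) O=S(=O)(N(c1ccccc1)S(=O)(=O)C(F)(F)F)C(F)(F)F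
Why: Conjugate addition of the Gilman cuprate to the β-methyl enone builds the gem-dimethyl carbon and gives the enolate regiospecifically, and its O-sulfonylation (enol triflate formation) fixes the double bond on the side of the quaternary carbon; no stereocenter is formed.

Step 2
Reactants: 3 3,3-dimethylcyclohex-1-en-1-yl trifluoromethanesulfonate; 4 (tributylstannyl)methanol
Product: 5 (3,3-dimethylcyclohex-1-en-1-yl)methanol
Conditions: Pd(PPh3)4 (5 mol %), LiCl (3 equiv), 1,4-dioxane, 100 °C
Reagents that add atoms: none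
Why: Migita–Kosugi–Stille hydroxymethylation, in which the alkenyl triflate adds oxidatively to zerovalent palladium and the α-oxygenated methylene is transferred from tin in preference to butyl.

Step 3
Reactants: 5 (3,3-dimethylcyclohex-1-en-1-yl)methanol
Product: 6 1-(chloromethyl)-3,3-dimethylcyclohex-1-ene
Conditions: NCS, PPh3, CH2Cl2, −20 °C to 0 °C
Reagents that add atoms: N-chlorosuccinimide O=C1CCC(=O)N1Cl
Why: Appel-type chlorination, in which chloride displaces the alkoxyphosphonium group at the primary carbon by SN2 without allylic transposition.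

Step 4
Reactants: 6 1-(chloromethyl)-3,3-dimethylcyclohex-1-ene
Product: 7 {[(1S)-2,2-dimethyl-6-methylidenecyclohexyl]methyl}dimethyl(propan-2-yloxy)silane
Conditions: (i-PrO)Me2SiCH2MgCl (1.3 equiv, from (i-PrO)Me2SiCH2Cl and Mg, Et2O), Cu(O2CC4H3S) (copper thiophene-2-carboxylate, 3 mol %), chiral BINOL-derived phosphoramidite ligand (3.3 mol %), CH2Cl2, −78 °C, slow addition
Reagents that add atoms: [(isopropoxy)dimethylsilyl]methylmagnesium chloride CC(C)O[Si](C)(C)C[Mg]Cl
Why: Copper-catalysed asymmetric allylic alkylation (SN2′) of an endocyclic allylic chloride by a Grignard reagent, in which attack at the ring CH creates the exocyclic methylene and the stereocenter under control of the chiral phosphoramidite–copper complex; the attacked carbon has the same steric environment as the β-carbon of 4,4-dimethylcyclohex-2-enone, which accepts organocopper nucleophiles well.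

Step 5
Reactants: 7 {[(1S)-2,2-dimethyl-6-methylidenecyclohexyl]methyl}dimethyl(propan-2-yloxy)silane
Product: 8 [(1S)-2,2-dimethyl-6-methylidenecyclohexyl]methanol
Conditions: 30% H2O2, KF, KHCO3, THF/MeOH (1:1), rt
Reagents that add atoms: hydrogen peroxide OO
Why: Tamao–Kumada oxidation, which turns the C–Si bond of the alkoxysilane into C–OH under mildly basic conditions that leave the 1,1-disubstituted alkene and the adjacent stereocenter untouched.

Step 6
Reactants: 8 [(1S)-2,2-dimethyl-6-methylidenecyclohexyl]methanol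
Product: 9 (2S)-2-(bromomethyl)-1,1-dimethyl-3-methylidenecyclohexane
Conditions: CBr4, PPh3, CH2Cl2, 0 °C
Reagents that add atoms: carbon tetrabromide BrC(Br)(Br)Br
Why: Appel bromination by SN2 at the primary carbon, which does not involve the stereocenter.

Step 7
Reactants: 10 geranyl bromide
Product: 11 (4E)-5,9-dimethyldeca-4,8-dienenitrile
Conditions: MeCN (3 equiv), n-BuLi (2.5 equiv), THF, −78 °C; then 10, −78 °C to −30 °C
Reagents that add atoms: acetonitrile CC#N
Why: SN2 alkylation of lithiated acetonitrile at the primary allylic carbon keeps the E-alkene and adds the carbon that becomes C4 of the butenolide together with its neighbouring chain methylene.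

Step 8
Reactants: 11 (4E)-5,9-dimethyldeca-4,8-dienenitrile
Product: 12 (4E,8E)-10-hydroxy-5,9-dimethyldeca-4,8-dienenitrile
Conditions: SeO2 (0.2 equiv), t-BuOOH (70% aq., 3 equiv), salicylic acid (0.1 equiv), CH2Cl2, rt
Reagents that add atoms: tert-butyl hydroperoxide CC(C)(C)OO
Why: Selenium dioxide allylic oxidation (Riley type, ene reaction then [2,3]-shift) hydroxylates the (E)-methyl group of the terminal, most accessible trisubstituted alkene and gives the (E)-allylic alcohol.

Step 9
Reactants: 12 (4E,8E)-10-hydroxy-5,9-dimethyldeca-4,8-dienenitrile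
Product: 13 (4E,8E)-10-bromo-5,9-dimethyldeca-4,8-dienenitrile
Conditions: CBr4, PPh3, CH2Cl2, −20 °C
Reagents that add atoms: carbon tetrabromide BrC(Br)(Br)Br
Why: Appel bromination of the primary allylic alcohol at low temperature proceeds by SN2 without allylic transposition or loss of alkene geometry.

Step 10
Reactants: 9 (2S)-2-(bromomethyl)-1,1-dimethyl-3-methylidenecyclohexane; 13 (4E,8E)-10-bromo-5,9-dimethyldeca-4,8-dienenitrile
Product: 15 (4E,8E)-11-[(1S)-2,2-dimethyl-6-methylidenecyclohexyl]-5,9-dimethylundeca-4,8-dienenitrile, via Grignard reagent 14 (not isolated)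
Conditions: 9, Mg, THF, 40 °C; then 13, Li2CuCl4 (3 mol %), THF, −78 °C to 0 °C
Reagents that add atoms: none
Why: Li2CuCl4-catalysed cross-coupling of a primary alkyl Grignard reagent with a primary allylic bromide takes place at the α-carbon with retention of the E-alkene and faster than addition to the nitrile at low temperature; the ring stereocenter is not touched.

Step 11
Reactants: 4 (tributylstannyl)methanol; 16 bromoacetyl bromide
Product: 17 (tributylstannyl)methyl bromoacetate
Conditions: pyridine, CH2Cl2, 0 °C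
Reagents that add atoms: none
Why: O-acylation of the primary alcohol by the acid bromide, which leaves the α-bromo ester ready for zinc insertion.

Step 12
Reactants: 15 (4E,8E)-11-[(1S)-2,2-dimethyl-6-methylidenecyclohexyl]-5,9-dimethylundeca-4,8-dienenitrile; 17 (tributylstannyl)methyl bromoacetate
Product: 20 (tributylstannyl)methyl (6E,10E)-13-[(1S)-2,2-dimethyl-6-methylidenecyclohexyl]-7,11-dimethyl-3-oxotrideca-6,10-dienoate, via Reformatsky reagent 18 (not isolated), via zinc enaminate 19 (not isolated)
Conditions: activated Zn (8 equiv), 17 (3 equiv, slow addition), THF, reflux; then 1 M aq. HCl, THF, rt, 30 min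
Reagents that add atoms: water O
Why: Blaise reaction, in which the Reformatsky reagent adds to the nitrile to give a chelated zinc enaminate that dilute acid hydrolyses to the β-keto ester, so that C3, C2, O1 and the stannylated C5 of the future lactone are attached to C4 in one operation.

Step 13
Reactants: 20 (tributylstannyl)methyl (6E,10E)-13-[(1S)-2,2-dimethyl-6-methylidenecyclohexyl]-7,11-dimethyl-3-oxotrideca-6,10-dienoate
Product: 22 (tributylstannyl)methyl (2Z,6E,10E)-13-[(1S)-2,2-dimethyl-6-methylidenecyclohexyl]-7,11-dimethyl-3-{[(trifluoromethyl)sulfonyl]oxy}trideca-2,6,10-trienoate, via lithium enolate 21 (not isolated)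
Conditions: Tf2O (1.5 equiv), sat. aq. LiOH, hexanes, 5 °C
Reagents that add atoms: trifluoromethanesulfonic anhydride O=S(=O)(OS(=O)(=O)C(F)(F)F)C(F)(F)F
Why: O-triflation of the chelated lithium (Z)-enolate of the β-keto ester under biphasic conditions should give the (Z)-enol triflate, which places the leaving group cis to the ester as the cyclisation requires; no stereocenter is formed.

Step 14
Reactants: 22 (tributylstannyl)methyl (2Z,6E,10E)-13-[(1S)-2,2-dimethyl-6-methylidenecyclohexyl]-7,11-dimethyl-3-{[(trifluoromethyl)sulfonyl]oxy}trideca-2,6,10-trienoate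
Product: 23 4-{(3E,7E)-10-[(1S)-2,2-dimethyl-6-methylidenecyclohexyl]-4,8-dimethyldeca-3,7-dien-1-yl}furan-2(5H)-one
Conditions: Pd2(dba)3 (5 mol %), AsPh3 (40 mol %), CuI (10 mol %), LiCl (3 equiv), NMP, 60 °C, syringe-pump addition to a final 0.005 M
Reagents that add atoms: none
Why: Zerovalent palladium inserts into the C4–OTf bond with retention, so that palladium sits cis to the ester; chloride exchange and copper-assisted intramolecular tin-to-palladium transfer of the α-acyloxymethyl carbon C5 (oxygen-activated, no β-hydrogen) give a six-membered oxapalladacycle, and reductive elimination forms the C4–C5 bond. The closest known reaction type is the Migita–Kosugi–Stille coupling of (hydroxymethyl)- and (acyloxymethyl)tributylstannanes with aryl and alkenyl halides or triflates, here run intramolecularly. The five-membered lactone closes with the C3=C4 double bond inside the ring (formally a 5-endo closure at C4), which is feasible because the bond is made by reductive elimination from the palladacycle and not by direct attack on the alkene. No stereocenter is formed, the C3=C4 geometry is fixed by the ring, and the (S)-centre in the cyclohexane is remote and untouched. The step needs the (Z)-enol triflate (secured in step 13), transfer of the oxygenated methylene in preference to butyl (secured by the α-oxygen and copper) and cyclisation in preference to intermolecular coupling (secured by high dilution); the three isolated alkenes are inert under these neutral conditions.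

Compound list
1 | 3-methylcyclohex-2-en-1-one | CC1=CC(=O)CCC1 | starting material
2 | lithium 3,3-dimethylcyclohex-1-en-1-olate | [Li+].[O-]C1=CC(C)(C)CCC1 | intermediate
3 | 3,3-dimethylcyclohex-1-en-1-yl trifluoromethanesulfonate | CC1(C)CCCC(OS(=O)(=O)C(F)(F)F)=C1 | intermediate
4 | (tributylstannyl)methanol | CCCC[Sn](CCCC)(CCCC)CO | starting material
5 | (3,3-dimethylcyclohex-1-en-1-yl)methanol | CC1(C)CCCC(CO)=C1 | intermediate
6 | 1-(chloromethyl)-3,3-dimethylcyclohex-1-ene | CC1(C)CCCC(CCl)=C1 | intermediate
7 | {[(1S)-2,2-dimethyl-6-methylidenecyclohexyl]methyl}dimethyl(propan-2-yloxy)silane | C=C1CCCC(C)(C)[C@@H]1C[Si](C)(C)OC(C)C | intermediate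
8 | [(1S)-2,2-dimethyl-6-methylidenecyclohexyl]methanol | C=C1CCCC(C)(C)[C@@H]1CO | intermediate
9 | (2S)-2-(bromomethyl)-1,1-dimethyl-3-methylidenecyclohexane | C=C1CCCC(C)(C)[C@@H]1CBr | intermediate
10 | geranyl bromide, (2E)-1-bromo-3,7-dimethylocta-2,6-diene | CC(C)=CCC/C(C)=C/CBr | starting material
11 | (4E)-5,9-dimethyldeca-4,8-dienenitrile | CC(C)=CCC/C(C)=C/CCC#N | intermediate
12 | (4E,8E)-10-hydroxy-5,9-dimethyldeca-4,8-dienenitrile | OC/C(C)=C/CC/C(C)=C/CCC#N | intermediate
13 | (4E,8E)-10-bromo-5,9-dimethyldeca-4,8-dienenitrile | BrC/C(C)=C/CC/C(C)=C/CCC#N | intermediate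
14 | {[(1S)-2,2-dimethyl-6-methylidenecyclohexyl]methyl}magnesium bromide | C=C1CCCC(C)(C)[C@@H]1C[Mg]Br | intermediate
15 | (4E,8E)-11-[(1S)-2,2-dimethyl-6-methylidenecyclohexyl]-5,9-dimethylundeca-4,8-dienenitrile | C=C1CCCC(C)(C)[C@@H]1CC/C(C)=C/CC/C(C)=C/CCC#N | intermediate
16 | bromoacetyl bromide | BrCC(Br)=O | starting material
17 | (tributylstannyl)methyl bromoacetate | CCCC[Sn](CCCC)(CCCC)COC(=O)CBr | intermediate
18 | bromo{2-oxo-2-[(tributylstannyl)methoxy]ethyl}zinc (Reformatsky reagent) | CCCC[Sn](CCCC)(CCCC)COC(=O)C[Zn]Br | intermediate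
19 | (tributylstannyl)methyl (2Z,6E,10E)-3-[(bromozincio)amino]-13-[(1S)-2,2-dimethyl-6-methylidenecyclohexyl]-7,11-dimethyltrideca-2,6,10-trienoate | C=C1CCCC(C)(C)[C@@H]1CC/C(C)=C/CC/C(C)=C/CC/C(N[Zn]Br)=C/C(=O)OC[Sn](CCCC)(CCCC)CCCC | intermediate
20 | (tributylstannyl)methyl (6E,10E)-13-[(1S)-2,2-dimethyl-6-methylidenecyclohexyl]-7,11-dimethyl-3-oxotrideca-6,10-dienoate | C=C1CCCC(C)(C)[C@@H]1CC/C(C)=C/CC/C(C)=C/CCC(=O)CC(=O)OC[Sn](CCCC)(CCCC)CCCC | intermediate
21 | lithium (2Z)-enolate of 20 | [Li+].C=C1CCCC(C)(C)[C@@H]1CC/C(C)=C/CC/C(C)=C/CC/C([O-])=C/C(=O)OC[Sn](CCCC)(CCCC)CCCC | intermediate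
22 | (tributylstannyl)methyl (2Z,6E,10E)-13-[(1S)-2,2-dimethyl-6-methylidenecyclohexyl]-7,11-dimethyl-3-{[(trifluoromethyl)sulfonyl]oxy}trideca-2,6,10-trienoate | C=C1CCCC(C)(C)[C@@H]1CC/C(C)=C/CC/C(C)=C/CC/C(OS(=O)(=O)C(F)(F)F)=C/C(=O)OC[Sn](CCCC)(CCCC)CCCC | intermediate
23 | 4-{(3E,7E)-10-[(1S)-2,2-dimethyl-6-methylidenecyclohexyl]-4,8-dimethyldeca-3,7-dien-1-yl}furan-2(5H)-one | C=C1CCCC(C)(C)[C@@H]1CC/C(C)=C/CC/C(C)=C/CCC1=CC(=O)OC1 | target

Total step count: 14 (six to bromide 9, three to bromide 13, one to reagent 17, four from the fragment union to 23).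
Longest linear sequence: 10 steps (steps 1 to 6, 10, 12, 13, 14).

Steps most likely to fail

Step 4. The organocopper may attack the unhindered CH2 terminus (SN2) instead of the ring carbon next to the quaternary centre, and facial discrimination at that hindered carbon may be incomplete. The fallback sets out from 5 and comes back at 8. Alcohol 5 is O-alkylated with (iodomethyl)tributylstannane (KH, THF) to tributyl{[(3,3-dimethylcyclohex-1-en-1-yl)methoxy]methyl}stannane F1. Treatment with n-BuLi at −78 °C brings about tin–lithium exchange and a Still–Wittig [2,3] rearrangement, which forms the hindered C–C bond intramolecularly and should give racemic (2,2-dimethyl-6-methylidenecyclohexyl)methanol F2. Lipase-catalysed acetylation (Burkholderia cepacia lipase, vinyl acetate, hexane) then converts the (R)-enantiomer into [(1R)-2,2-dimethyl-6-methylidenecyclohexyl]methyl acetate F3 and leaves 8, which is separated by chromatography.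

Step 14. Intramolecular tin-to-palladium transfer may be slow because the ester prefers the conformation that holds C5 away from C4, so that intermolecular coupling to oligomers, protodestannylation or decay of the triflate could take over. The fallback sets out from 15, comes back at 23 and closes the same bond by carbonyl addition instead of cross-coupling.
- A Blaise reaction of 15 with methyl bromoacetate (Zn, THF, reflux; then 1 M HCl) gives methyl (6E,10E)-13-[(1S)-2,2-dimethyl-6-methylidenecyclohexyl]-7,11-dimethyl-3-oxotrideca-6,10-dienoate F4.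
- Cold saponification (LiOH, THF/H2O, 0 °C) gives lithium (6E,10E)-13-[(1S)-2,2-dimethyl-6-methylidenecyclohexyl]-7,11-dimethyl-3-oxotrideca-6,10-dienoate F5, which is alkylated in the same flask with chloromethyl chlorosulfate (n-Bu4NHSO4, NaHCO3, CH2Cl2/H2O) to chloromethyl (6E,10E)-13-[(1S)-2,2-dimethyl-6-methylidenecyclohexyl]-7,11-dimethyl-3-oxotrideca-6,10-dienoate F6.
- A Finkelstein exchange (NaI, acetone) gives iodomethyl (6E,10E)-13-[(1S)-2,2-dimethyl-6-methylidenecyclohexyl]-7,11-dimethyl-3-oxotrideca-6,10-dienoate F7.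
- SmI2 (2.2 equiv, THF, −78 °C) then effects an intramolecular Barbier reaction, in which the acyloxymethyl carbon C5 adds to the C4 ketone and closes the lactone, giving 4-{(3E,7E)-10-[(1S)-2,2-dimethyl-6-methylidenecyclohexyl]-4,8-dimethyldeca-3,7-dien-1-yl}-4-hydroxydihydrofuran-2(3H)-one F8 (both C4 epimers).
- Dehydration of F8 (MsCl, Et3N, CH2Cl2, 0 °C) gives 23.

Step 10. Homocoupling during Grignard formation from the hindered bromide and attack at the γ-carbon of the allylic bromide (SN2′) would lower the yield of the fragment union. The fallback sets out from 8 and comes back at 15. Alcohol 8 is converted with PhSSPh and PBu3 into {[(1S)-2,2-dimethyl-6-methylidenecyclohexyl]methyl}(phenyl)sulfane F9. Oxidation with (NH4)6Mo7O24 (cat.) and H2O2 in EtOH at 0 °C gives ({[(1S)-2,2-dimethyl-6-methylidenecyclohexyl]methyl}sulfonyl)benzene F10. This is deprotonated with n-BuLi (THF, −78 °C) and alkylated with 13 to (4E,8E)-11-[(1S)-2,2-dimethyl-6-methylidenecyclohexyl]-5,9-dimethyl-11-(phenylsulfonyl)undeca-4,8-dienenitrile F11. Reductive desulfonylation (sodium amalgam, Na2HPO4, MeOH, −20 °C) then gives 15.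

Further compounds
F1 | step 4 | tributyl{[(3,3-dimethylcyclohex-1-en-1-yl)methoxy]methyl}stannane | CC1(C)CCCC(COC[Sn](CCCC)(CCCC)CCCC)=C1
F2 | step 4 | racemic (2,2-dimethyl-6-methylidenecyclohexyl)methanol | C=C1CCCC(C)(C)C1CO
F3 | step 4 | [(1R)-2,2-dimethyl-6-methylidenecyclohexyl]methyl acetate | C=C1CCCC(C)(C)[C@H]1COC(C)=O
F4 | step 14 | methyl (6E,10E)-13-[(1S)-2,2-dimethyl-6-methylidenecyclohexyl]-7,11-dimethyl-3-oxotrideca-6,10-dienoate | C=C1CCCC(C)(C)[C@@H]1CC/C(C)=C/CC/C(C)=C/CCC(=O)CC(=O)OC
F5 | step 14 | lithium (6E,10E)-13-[(1S)-2,2-dimethyl-6-methylidenecyclohexyl]-7,11-dimethyl-3-oxotrideca-6,10-dienoate | [Li+].C=C1CCCC(C)(C)[C@@H]1CC/C(C)=C/CC/C(C)=C/CCC(=O)CC(=O)[O-]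
F6 | step 14 | chloromethyl (6E,10E)-13-[(1S)-2,2-dimethyl-6-methylidenecyclohexyl]-7,11-dimethyl-3-oxotrideca-6,10-dienoate | C=C1CCCC(C)(C)[C@@H]1CC/C(C)=C/CC/C(C)=C/CCC(=O)CC(=O)OCCl
F7 | step 14 | iodomethyl (6E,10E)-13-[(1S)-2,2-dimethyl-6-methylidenecyclohexyl]-7,11-dimethyl-3-oxotrideca-6,10-dienoate | C=C1CCCC(C)(C)[C@@H]1CC/C(C)=C/CC/C(C)=C/CCC(=O)CC(=O)OCI
F8 | step 14 | 4-{(3E,7E)-10-[(1S)-2,2-dimethyl-6-methylidenecyclohexyl]-4,8-dimethyldeca-3,7-dien-1-yl}-4-hydroxydihydrofuran-2(3H)-one | C=C1CCCC(C)(C)[C@@H]1CC/C(C)=C/CC/C(C)=C/CCC1(O)CC(=O)OC1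
F9 | step 10 | {[(1S)-2,2-dimethyl-6-methylidenecyclohexyl]methyl}(phenyl)sulfane | C=C1CCCC(C)(C)[C@@H]1CSc1ccccc1
F10 | step 10 | ({[(1S)-2,2-dimethyl-6-methylidenecyclohexyl]methyl}sulfonyl)benzene | C=C1CCCC(C)(C)[C@@H]1CS(=O)(=O)c1ccccc1
F11 | step 10 | (4E,8E)-11-[(1S)-2,2-dimethyl-6-methylidenecyclohexyl]-5,9-dimethyl-11-(phenylsulfonyl)undeca-4,8-dienenitrile | C=C1CCCC(C)(C)[C@@H]1C(C/C(C)=C/CC/C(C)=C/CCC#N)S(=O)(=O)c1ccccc1
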